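The target is an open-chain ester without stereocentres. Ring A (3,4-dimethoxyphenyl) ends the C3 acyl chain, ring B (the same arene) ends the C3 alkoxy chain, and the chains meet at O–C(=O).
Enabling feature: both ring-bearing atoms are unbranched terminal CH2 groups (ring A C1–CH2CH2C(=O) and ring B C1–CH2CH2CH2O). At the alkene oxidation level each is therefore the =CH2 end of a monosubstituted alkene. Deleting rings A and B leaves allyl acrylate, whose ester C=O polarises one alkene and can chelate palladium at the other.
Key disconnection: the ring A C1–CH2 bond and, in the same flask, the ring B C1–CH2 bond. Both come from a twofold Heck–Matsuda arylation of allyl acrylate with 3,4-dimethoxybenzenediazonium tetrafluoroborate (from 3,4-dimethoxyaniline), so the whole C22 skeleton is assembled in one operation.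
The two E-alkenes left by the coupling are a temporary oxidation level and are removed last by non-hydrogenolytic homogeneous hydrogenation.
No ring is formed in the route: rings A and B are bought intact in the aniline.

Key step: step 2

Remark: the target holds no stereocentre and no C=C bond. The E geometry of the alkene intermediates is drawn as expected from the Heck mechanism and is erased in the last step.

Step 1
Reactants: 1 3,4-dimethoxyaniline
Product: 2 3,4-dimethoxybenzenediazonium tetrafluoroborate
Conditions: NaNO2 (1.05 equiv), 48% aq HBF4 (2.5 equiv), H2O, 0 °C; filter, wash with cold Et2O, dry in vacuo in the dark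
Reagents that add atoms: sodium nitrite, [Na+].[O-]N=O; tetrafluoroboric acid, [H+].F[B-](F)(F)F
Why: Classical diazotisation (N-nitrosation by nitrous acid, then dehydration), in which the sparingly soluble tetrafluoroborate should precipitate from cold water and so be withdrawn from unreacted aniline, which suppresses azo coupling.

Step 2
Reactants: 2 3,4-dimethoxybenzenediazonium tetrafluoroborate (two equivalents react); 3 allyl acrylate
Product: 5 (E)-3-(3,4-dimethoxyphenyl)allyl (E)-3-(3,4-dimethoxyphenyl)acrylate, via allyl (E)-3-(3,4-dimethoxyphenyl)acrylate 4 (not isolated)
Conditions: 2 (2.4 equiv, added in portions), Pd2(dba)3 (4 mol %), NaOAc (6 equiv), PhCN, 25 °C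
Reagents that add atoms: none
Why: Twofold Heck–Matsuda arylation: 2 loses N2 on oxidative addition to zerovalent palladium and the resulting cationic, phosphine-free arylpalladium species delivers its ring carbon C1 to the unsubstituted =CH2 terminus of an alkene of 3 by syn insertion, after which bond rotation and syn β-hydride elimination of a benzylic hydrogen release the E-alkene and NaOAc strips HBF4 from the palladium hydride to close the cycle; the sequence should run first at the more reactive acrylate alkene (giving 4, ring A attached) and then at the allyl alkene (ring B attached). The closest known reaction types are the Heck–Matsuda arylation of acrylate esters and the Heck–Matsuda arylation of allylic acetates with retention of the acyloxy group, both of which run at room temperature with Pd2(dba)3 and NaOAc in a nitrile solvent, so one set of conditions should serve both termini. No ring is closed and no stereocentre is made; both alkene geometries follow from the syn-insertion/syn-elimination sequence and are erased in step 3. Linear (terminal) regioselectivity is secured at the acrylate by the polarisation of the alkene by the ester C=O and at the allyl end by the free =CH2 terminus together with chelation of cationic palladium by the carbonyl oxygen of the ester, which also holds the C–O bond out of the alignment needed for β-acyloxy elimination. Chemoselectivity against ionisation of the allylic ester is secured because the diazonium ion consumes ligand-free zerovalent palladium at 25 °C far faster than a π-allyl complex can form, and the mild temperature with only a small excess of 2 should hold back a further arylation of the cinnamate alkene just formed. Migration of the allyl-side double bond along the chain would be harmless, since step 3 saturates it wherever it lies.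

Step 3
Reactants: 5 (E)-3-(3,4-dimethoxyphenyl)allyl (E)-3-(3,4-dimethoxyphenyl)acrylate
Product: 6 3-(3,4-dimethoxyphenyl)propyl 3-(3,4-dimethoxyphenyl)propanoate (CNP0122973.0)
Conditions: H2 (4 atm), RhCl(PPh3)3 (5 mol %), THF/t-BuOH 1:1, 40 °C
Reagents that add atoms: none
Why: Homogeneous hydrogenation with RhCl(PPh3)3 should saturate both E-1,2-disubstituted alkenes by the dihydride/olefin-insertion pathway without the surface π-allyl pathway that cleaves cinnamylic C–O bonds on heterogeneous palladium, while the arenes, methyl ethers and ester are inert.

Compound list
1 | 3,4-dimethoxyaniline | COc1ccc(N)cc1OC | starting material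
2 | 3,4-dimethoxybenzenediazonium tetrafluoroborate | COc1ccc([N+]#N)cc1OC.F[B-](F)(F)F | intermediate
3 | allyl acrylate (prop-2-enyl prop-2-enoate) | C=CCOC(=O)C=C | starting material
4 | allyl (E)-3-(3,4-dimethoxyphenyl)acrylate | C=CCOC(=O)/C=C/c1ccc(OC)c(OC)c1 | intermediate
5 | (E)-3-(3,4-dimethoxyphenyl)allyl (E)-3-(3,4-dimethoxyphenyl)acrylate | COc1ccc(/C=C/COC(=O)/C=C/c2ccc(OC)c(OC)c2)cc1OC | intermediate
6 | 3-(3,4-dimethoxyphenyl)propyl 3-(3,4-dimethoxyphenyl)propanoate | COc1ccc(CCCOC(=O)CCc2ccc(OC)c(OC)c2)cc1OC | target

Total step count: 3. Longest linear sequence: 3 (1 → 2 → 5 → 6).

Steps most likely to fail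

1. Step 2. Several processes could spoil the coupling:
- ionisation of the allylic C–O bond by zerovalent palladium;
- β-acyloxy elimination after insertion at the allyl terminus;
- stalling after the first arylation;
- further arylation of the cinnamate alkene;
- radical polymerisation of the diene ester.

The fallback sets out from 2 and comes back at 6. Commercial 3-(3,4-dimethoxyphenyl)propan-1-ol F1 would be acylated with acryloyl chloride (Et3N, CH2Cl2, 0 °C) to 3-(3,4-dimethoxyphenyl)propyl acrylate F2, so that no allylic ester ever meets palladium. A single Heck–Matsuda arylation of F2 with 2 (Pd2(dba)3, NaOAc, MeCN, 25 °C) should give 3-(3,4-dimethoxyphenyl)propyl (E)-3-(3,4-dimethoxyphenyl)acrylate F3. Ordinary hydrogenation (H2, 10% Pd/C, EtOAc, 25 °C), now free of any hydrogenolysis issue, should then give 6.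

2. Step 3. Turnover may be slow at the conjugated cinnamate alkene, or rhodium may induce ionisation at the electron-rich cinnamylic position. The fallback sets out from 5 and comes back at 6, and it leaves metal catalysis altogether. Concerted transfer of H2 from diimide, generated from 2-nitrobenzenesulfonyl hydrazide (excess in repeated charges, Et3N, CH2Cl2, 25 °C), should saturate both alkenes and cannot touch the C–O bond. No new compound lies on this way.

3. Step 1. The freshly formed diazonium ion may undergo azo coupling with unreacted electron-rich aniline, or the salt may decompose during isolation and drying. The fallback sets out from 3 and comes back at 5, and it gives up the diazonium electrophile. Commercial 4-iodo-1,2-dimethoxybenzene F4 (2.4 equiv) would be used in a phosphine-free, silver-mediated Mizoroki–Heck arylation (Pd(OAc)2, Ag2CO3, PhMe, 90 °C). This reaction type is known for acrylates and for allylic esters with retention of the acyloxy group. Silver abstracts iodide to give the same cationic arylpalladium species.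

Further compounds
F1 | step 2 | 3-(3,4-dimethoxyphenyl)propan-1-ol | COc1ccc(CCCO)cc1OC
F2 | step 2 | 3-(3,4-dimethoxyphenyl)propyl acrylate | COc1ccc(CCCOC(=O)C=C)cc1OC
F3 | step 2 | 3-(3,4-dimethoxyphenyl)propyl (E)-3-(3,4-dimethoxyphenyl)acrylate | COc1ccc(CCCOC(=O)/C=C/c2ccc(OC)c(OC)c2)cc1OC
F0 | step 3 | none | none
F4 | step 1 | 4-iodo-1,2-dimethoxybenzene | COc1ccc(I)cc1OC
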